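**Analysis of the target**

Compound 22 is an achiral diaryl ether: two benzene rings joined through one oxygen, with no stereocenter and no further ring. Ring A, numbered from the ether carbon C1, carries hydroxyls at C2 and C4 and a pentyl chain at C6. This is the skeleton of olivetol (1) with one extra oxygen at the carbon between the pentyl group and a hydroxyl, and as a free 1,2,4-trioxygenated benzene it is easily oxidised. Ring B carries the methyl ester at C1, the ether oxygen at C2, hydrogen at C3, methoxy at C4, hydrogen at C5 and the pentanoyl group at C6, so the ester sits between the aryloxy group and the ketone. Two lactonisations threaten this ester. A hydroxyl at the benzylic carbon of the C6 side chain would close a five-membered lactone onto it, and the ring A C2 phenol can reach it across the ether oxygen to close a seven-membered lactone. The ketone must therefore never pass through a free carbinol, and the phenols are best released last under neutral conditions. The ether is hard to make by coupling two benzene rings, because its ring A carbon has two ortho substituents and its ring B carbon lies next to the ester. The strategy rests on two features of ring B. Its atoms C2, C3, C4 and C5 carry O, H, O and H, which is the pattern of C6, C5, C4 and C3 of a 6-aryloxy-4-methoxy-2-pyranone. Its neighbours C1 and C6 carry two adjacent carbon substituents, which is the pattern of an alkyne with an ester at one end and a masked acyl group at the other.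

**Retrosynthetic reasoning**

22 from 21. The last bonds cut are the two O–benzyl bonds on ring A. Both phenols stay masked to the end because the free ring is oxidation-prone and its C2 hydroxyl can attack the ester. The forward step has to cleave two benzyl aryl ethers without reducing the aryl ketone.

21 from 20. The ring B ketone is traced back to a 1,3-dioxolane. The mask is kept at the ketone oxidation level on purpose. A protected carbinol at this carbon would, once freed, attack the neighbouring ester and close the five-membered lactone, which would then have to be reopened, oxidised and re-esterified. A ketal never passes through the alcohol, withstands heat and base, and is only an inductive acceptor, which matters for the next disconnection.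

20 from 12 and 18. Ring B is cut at C1–C2 and C5–C6, which are the two bonds formed when the diene of pyranone 12 adds across the triple bond of ynoate 18. The bridged lactone 19 then aromatises by decarboxylation. This cut is chosen because it builds ring B around an ether oxygen that is already in place, and it sets all four substituents of ring B in one operation. The forward reaction has to control one thing, the orientation of the alkyne. The ester must end up beside the aryloxy carbon and the ketal-bearing carbon beside the unsubstituted pyranone C3.

12 from 6 and 11. The aryl–O bond is cut on the pyranone side. C6 of chloropyranone 11 is an acyl-type carbon, so the hindered phenol 6 is attached by addition–elimination and not by coupling of two crowded benzene rings.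

6 from 4, 3 and 1. The phenolic C–O bond of 6 is traced to the formyl group of aldehyde 4 by an oxidative aryl migration. The benzyl ethers come off to give 3, and the formyl C–C bond is cut to return olivetol (1). Formylation places the future oxygen at the only kind of ring position that gives the 2,4-dihydroxy-6-pentyl pattern.

11 from 9, 8 and 7. The chloropyranone is the cyclised form of the bis(acid chloride) 10 of diacid 9, whose five carbons are those of the 3-oxoglutarate diester 7. The enol ether is installed at the diester stage (8), where the symmetry of 7 removes any regiochemical question. A pyranone assembled from two three-carbon malonyl units would carry a superfluous carbonyl substituent at C3, so the five-carbon chain is the correct source.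

18 from 15, 16, 14 and 13. The ester carbon is cut from the alkyne terminus, leaving ketal alkyne 15 and chloroformate 16. The ketal is traced to ynone 14 and this to the commercial alkynol 13.

**Alternatives that were turned down**

Alternative 1: The ester and the ring A C2 hydroxyl are traced back to the seven-membered lactone of depsidone A2, and this to the spiro quinone monoketal A1, in which ring A is a cyclohexadienone whose spiro carbon carries both oxygens. In the forward key step BF3·OEt2 activates the dienone and the acyloxy oxygen moves to the neighbouring unsubstituted ring carbon. The six-membered dioxinone becomes the seven-membered lactone and ring A rearomatises to A2. Methanolysis then opens the lactone to the target.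
- For: the route is biomimetic. The migration can only end at the ring carbon that bears hydrogen, because the other neighbour bears the pentyl chain. The last step frees ester and phenol together without protecting groups, and on this point it is stronger than the chosen route, which needs benzyl ethers and an oxidation to place the ring A oxygen.
- Against: A1 has to be made by oxidative spirocyclisation of an aryl ester or diaryl ether of a fully substituted ring B acid. The hindered C–O bond formation is thus only moved earlier, onto an acid that exists as a lactol because of its ortho ketone and is a poor acylating agent. Under the Lewis acid the aryloxy oxygen could migrate in place of the acyloxy oxygen, or the ketal could fragment. The closing methanolysis is an equilibrium run on an unprotected, air-sensitive polyphenol.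
- Comparison: ring B must be made separately by classical aromatic chemistry, so the step count should be higher. The chosen strategy offers instead a convergent construction of ring B with all four substituents set at once.

Alternative 2: Ring A is cut into the four-carbon vinylketene derived from diazo ketone A3 and the two-carbon siloxyalkyne A4. In the forward key step visible light triggers the Wolff rearrangement of A3. The vinylketene adds A4 by [2+2] cycloaddition, the cyclobutenone opens, and 6π electrocyclisation and tautomerisation give A5, the target with its ring A C4 oxygen silylated (Danheiser benzannulation).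
- For: the two ring A oxygens emerge differentiated, and A5 is one desilylation from the target, which is shorter than the end of the chosen route. The ether oxygen is introduced as an unhindered vinylogous ester.
- Against: ring B must be complete, with its free pentanoyl ketone, before the key step. The diazo transfer needed for A3 is enolate chemistry beside a second enolisable ketone and an ester. The photochemical step runs in the presence of an aryl ketone with γ-hydrogens, which invites Norrish type 2 cleavage and photoenolisation. A4 is a sensitive reagent.
- Comparison: the chosen key step is thermal, the ketone is masked during it, and both partners come from commodity chemicals in three or four steps each.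

Alternative 3: Ring B is cut into three alkynes, the ester-tethered diyne A6 and methoxyacetylene A7. In the forward key step Cp*RuCl(cod) forms a ruthenacycle from A6, inserts A7 and releases phthalide A8. Three C–C bonds, ring B and the fused lactone form together.
- For: it forms more bonds in one step than any other option, and here it is stronger than the chosen strategy. The tether fixes the ester carbon beside the butyl-bearing carbon.
- Against: A6 contains an aryl ynol ether conjugated to an ester, a very polarised and hydrolytically fragile alkyne that must be built on the hindered phenol. A7 is volatile and polymerises. The orientation of A7 depends on the catalyst and not on the tether. Above all A8 is the five-membered lactone that the chosen route is designed to avoid. It would have to be opened, oxidised and re-esterified through a keto acid that exists as a lactol, which costs three or more steps.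
- Comparison: the chosen strategy needs no transition metal in the ring-forming step, draws its regiochemistry from the polarisation of only two components, and delivers the ketone oxidation level and the open methyl ester directly.

Key step: step 11

Remarks on the chemistry:
- Compounds 8, 9 and 10 are drawn as the E isomers expected under equilibrating conditions. The double-bond geometry is erased in step 6.
- Alkynol 13 is used as the racemate and its stereocenter is destroyed in step 8. Lactone 19 is a racemic transient whose bridgehead centers vanish on aromatisation.

**Route**

Step 1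
Reactants: 1 olivetol (5-pentylbenzene-1,3-diol)
Product: 3 2,4-dihydroxy-6-pentylbenzaldehyde, via aryl iminium chloride 2 (not isolated)
Conditions: POCl3, DMF, 0 °C to rt; then H2O, 50 °C
Reagents that add atoms: N,N-dimethylformamide, CN(C)C=O (formyl carbon); water, O (formyl oxygen)
Why: Vilsmeier–Haack formylation; the resorcinol should be attacked para to one hydroxyl and ortho to the other (the two such positions are equivalent) and not at the more crowded carbon between the hydroxyls, and water hydrolyses iminium salt 2 to the aldehyde.

Step 2
Reactants: 3 2,4-dihydroxy-6-pentylbenzaldehyde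
Product: 4 2,4-bis(benzyloxy)-6-pentylbenzaldehyde
Conditions: BnBr, K2CO3, DMF, 60 °C
Reagents that add atoms: benzyl bromide, BrCc1ccccc1
Why: Williamson ether synthesis; the para hydroxyl reacts readily and the chelated ortho hydroxyl follows on warming with excess halide, and the benzyl ethers should survive every later step up to the final hydrogenolysis.

Step 3
Reactants: 4 2,4-bis(benzyloxy)-6-pentylbenzaldehyde
Product: 6 2,4-bis(benzyloxy)-6-pentylphenol, via aryl formate 5 (not isolated)
Conditions: mCPBA, CH2Cl2, 0 °C to rt; then K2CO3 (cat.), MeOH, rt, under argon
Reagents that add atoms: 3-chloroperoxybenzoic acid, OOC(=O)c1cccc(Cl)c1 (phenolic oxygen)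
Why: Dakin-type oxidation through a Baeyer–Villiger shift; the electron-rich aryl group with ortho and para oxygens migrates in preference to hydride, and mild methanolysis of formate 5 frees the phenol without touching the benzyl ethers.

Step 4
Reactants: 7 dimethyl 3-oxopentanedioate
Product: 8 dimethyl (E)-3-methoxypent-2-enedioate
Conditions: HC(OMe)3, H2SO4 (cat.), MeOH, 50 °C
Reagents that add atoms: trimethyl orthoformate, COC(OC)OC
Why: Acid-catalysed enol ether formation from a β-keto ester through the dimethyl ketal and loss of methanol; the conjugated enol ether is the thermodynamic product.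

Step 5
Reactants: 8 dimethyl (E)-3-methoxypent-2-enedioate
Product: 9 (E)-3-methoxypent-2-enedioic acid
Conditions: NaOH (aq), MeOH, 0 °C to rt; then HCl to pH 2, 0 °C
Reagents that add atoms: sodium hydroxide, [Na+].[OH-] (carboxyl oxygens)
Why: Saponification; β-alkoxyacrylates tolerate aqueous hydroxide, and cold, brief acidification should keep the enol ether intact.

Step 6
Reactants: 9 (E)-3-methoxypent-2-enedioic acid
Product: 11 6-chloro-4-methoxy-2H-pyran-2-one, via bis(acid chloride) 10 (not isolated)
Conditions: (COCl)2, DMF (cat.), CH2Cl2, 0 °C to rt; then PhMe, 60 °C
Reagents that add atoms: oxalyl chloride, ClC(=O)C(=O)Cl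
Why: Cyclisation of a glutaconic acid to a 6-chloro-2-pyranone through its bis(acid chloride); the carbonyl oxygen of the push–pull β-methoxyenoyl chloride acylates the second acid chloride in a six-membered ring and loss of HCl gives the conjugated pyranone, and the E geometry of 9 holds the two carboxyl carbons cis as this requires.

Step 7
Reactants: 6 2,4-bis(benzyloxy)-6-pentylphenol; 11 6-chloro-4-methoxy-2H-pyran-2-one
Product: 12 6-[2,4-bis(benzyloxy)-6-pentylphenoxy]-4-methoxy-2H-pyran-2-one
Conditions: Cs2CO3, 4 Å MS, MeCN, 0 °C to rt
Reagents that add atoms: none
Why: Addition–elimination at C6 of the chloropyranone, which behaves as a vinylogous acid chloride; attack at the lactone carbonyl would open the ring to an acyl chloride that recloses to the same product, so both modes converge, and C-arylation is excluded because both ortho positions and the para position of the phenoxide are substituted.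

Step 8
Reactants: 13 hept-1-yn-3-ol (racemic)
Product: 14 hept-1-yn-3-one
Conditions: Dess–Martin periodinane, CH2Cl2, 0 °C to rt
Reagents that add atoms: none
Why: Dess–Martin oxidation of a secondary propargylic alcohol; the neutral conditions leave the terminal alkyne untouched, and the volatile ynone is carried on as a concentrated solution.

Step 9
Reactants: 14 hept-1-yn-3-one
Product: 15 2-butyl-2-ethynyl-1,3-dioxolane
Conditions: TMSOCH2CH2OTMS, TMSOTf (cat.), CH2Cl2, −78 to −20 °C
Reagents that add atoms: 1,2-bis(trimethylsilyloxy)ethane, C[Si](C)(C)OCCO[Si](C)(C)C
Why: Silyl-transfer ketalisation catalysed by TMSOTf; the absence of free alcohol and protic acid at low temperature should suppress conjugate addition to the ynone, and formation of the Si–O–Si bond drives the exchange.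

Step 10
Reactants: 15 2-butyl-2-ethynyl-1,3-dioxolane; 16 methyl chloroformate
Product: 18 methyl 3-(2-butyl-1,3-dioxolan-2-yl)prop-2-ynoate, via lithium acetylide 17 (not isolated)
Conditions: n-BuLi, THF, −78 °C; then 16, −78 to 0 °C
Reagents that add atoms: none
Why: Deprotonation of the terminal alkyne and C-acylation of the lithium acetylide by the chloroformate, a standard ynoate synthesis; the ketal is inert to the base.

Step 11
Reactants: 12 6-[2,4-bis(benzyloxy)-6-pentylphenoxy]-4-methoxy-2H-pyran-2-one; 18 methyl 3-(2-butyl-1,3-dioxolan-2-yl)prop-2-ynoate
Product: 20 methyl 2-[2,4-bis(benzyloxy)-6-pentylphenoxy]-6-(2-butyl-1,3-dioxolan-2-yl)-4-methoxybenzoate, via bridged lactone 19 (not isolated)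
Conditions: 18 (excess), o-xylene, 145 °C, sealed tube
Reagents that add atoms: none
Why: The pyranone diene C3=C4–C5=C6 of 12 and the triple bond of 18 should combine in a normal-demand, asynchronous [4+2] cycloaddition to the 2-oxabicyclo[2.2.2]octadienone 19, which loses CO2 by retro-[4+2] and aromatises irreversibly to 20. The closest known reaction type is the Diels–Alder reaction of alkoxy-2-pyranones with ynoates followed by CO2 extrusion. Ring B is closed by this intermolecular cycloaddition, which forms its C5–C6 and C1–C2 bonds, and the lactone bridge is only transient. No stereocenter survives, since the two bridgehead centers of 19 are lost on aromatisation. The selectivity required is the orientation of the alkyne. Pyranone C3 is the nucleophilic terminus, being β to the 4-methoxy group and conjugated with the 6-aryloxy group, and it should bond to the ynoate carbon β to the ester, which carries the largest LUMO coefficient. The ester is the only π-acceptor on the alkyne, because the ketone is present as a dioxolane that withdraws only inductively. Sterics point the same way, as the ketal-bearing carbon joins the unsubstituted C3 and not C6 with its bulky aryloxy group.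

Step 12
Reactants: 20 methyl 2-[2,4-bis(benzyloxy)-6-pentylphenoxy]-6-(2-butyl-1,3-dioxolan-2-yl)-4-methoxybenzoate
Product: 21 methyl 2-[2,4-bis(benzyloxy)-6-pentylphenoxy]-4-methoxy-6-pentanoylbenzoate
Conditions: 1 M HCl, THF, 40 °C
Reagents that add atoms: water, O (ketone oxygen)
Why: Acid-catalysed ketal hydrolysis through the benzylic oxocarbenium ion; the ketone appears directly at its final oxidation level, so no hydroxyl is ever free beside the ester, and the benzyl ethers, the diaryl ether and the hindered methyl ester should be stable to dilute acid at this temperature.

Step 13
Reactants: 21 methyl 2-[2,4-bis(benzyloxy)-6-pentylphenoxy]-4-methoxy-6-pentanoylbenzoate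
Product: 22 methyl 2-(2,4-dihydroxy-6-pentylphenoxy)-4-methoxy-6-pentanoylbenzoate
Conditions: H2 (1 atm), 10% Pd/C, EtOAc, rt
Reagents that add atoms: none
Why: Catalytic hydrogenolysis of the two benzyl aryl ethers under neutral conditions, which should be faster than reduction of the hindered aryl ketone; the air-sensitive product is obtained by filtration and evaporation, without acid or base that could close the seven-membered lactone.

**Compound list**

1 | olivetol (5-pentylbenzene-1,3-diol) | CCCCCc1cc(O)cc(O)c1 | starting material
2 | N-[(2,4-dihydroxy-6-pentylphenyl)methylidene]-N-methylmethanaminium chloride | CCCCCc1cc(O)cc(O)c1C=[N+](C)C.[Cl-] | intermediate (not isolated)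
3 | 2,4-dihydroxy-6-pentylbenzaldehyde | CCCCCc1cc(O)cc(O)c1C=O | intermediate
4 | 2,4-bis(benzyloxy)-6-pentylbenzaldehyde | CCCCCc1cc(OCc2ccccc2)cc(OCc2ccccc2)c1C=O | intermediate
5 | 2,4-bis(benzyloxy)-6-pentylphenyl formate | CCCCCc1cc(OCc2ccccc2)cc(OCc2ccccc2)c1OC=O | intermediate (not isolated)
6 | 2,4-bis(benzyloxy)-6-pentylphenol | CCCCCc1cc(OCc2ccccc2)cc(OCc2ccccc2)c1O | intermediate
7 | dimethyl 3-oxopentanedioate | COC(=O)CC(=O)CC(=O)OC | starting material
8 | dimethyl (E)-3-methoxypent-2-enedioate | COC(=O)/C=C(/OC)CC(=O)OC | intermediate
9 | (E)-3-methoxypent-2-enedioic acid | OC(=O)/C=C(/OC)CC(=O)O | intermediate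
10 | (E)-3-methoxypent-2-enedioyl dichloride | ClC(=O)/C=C(/OC)CC(=O)Cl | intermediate (not isolated)
11 | 6-chloro-4-methoxy-2H-pyran-2-one | COc1cc(Cl)oc(=O)c1 | intermediate
12 | 6-[2,4-bis(benzyloxy)-6-pentylphenoxy]-4-methoxy-2H-pyran-2-one | CCCCCc1cc(OCc2ccccc2)cc(OCc2ccccc2)c1Oc1cc(OC)cc(=O)o1 | intermediate
13 | hept-1-yn-3-ol (racemic) | CCCCC(O)C#C | starting material
14 | hept-1-yn-3-one | CCCCC(=O)C#C | intermediate
15 | 2-butyl-2-ethynyl-1,3-dioxolane | CCCCC1(C#C)OCCO1 | intermediate
16 | methyl chloroformate | COC(=O)Cl | starting material
17 | lithium (2-butyl-1,3-dioxolan-2-yl)acetylide | [Li]C#CC1(CCCC)OCCO1 | intermediate (not isolated)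
18 | methyl 3-(2-butyl-1,3-dioxolan-2-yl)prop-2-ynoate | CCCCC1(C#CC(=O)OC)OCCO1 | intermediate
19 | methyl 1-[2,4-bis(benzyloxy)-6-pentylphenoxy]-5-(2-butyl-1,3-dioxolan-2-yl)-8-methoxy-3-oxo-2-oxabicyclo[2.2.2]octa-5,7-diene-6-carboxylate (racemic) | O=C1OC2(Oc3c(CCCCC)cc(OCc4ccccc4)cc3OCc5ccccc5)C=C(OC)C1C(C6(CCCC)OCCO6)=C2C(=O)OC | intermediate (not isolated)
20 | methyl 2-[2,4-bis(benzyloxy)-6-pentylphenoxy]-6-(2-butyl-1,3-dioxolan-2-yl)-4-methoxybenzoate | CCCCCc1cc(OCc2ccccc2)cc(OCc2ccccc2)c1Oc1cc(OC)cc(C2(CCCC)OCCO2)c1C(=O)OC | intermediate
21 | methyl 2-[2,4-bis(benzyloxy)-6-pentylphenoxy]-4-methoxy-6-pentanoylbenzoate | CCCCCc1cc(OCc2ccccc2)cc(OCc2ccccc2)c1Oc1cc(OC)cc(C(=O)CCCC)c1C(=O)OC | intermediate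
22 | methyl 2-(2,4-dihydroxy-6-pentylphenoxy)-4-methoxy-6-pentanoylbenzoate | CCCCCc1cc(O)cc(O)c1Oc1cc(OC)cc(C(=O)CCCC)c1C(=O)OC | target

**Step count and least certain steps**

Total: 13 steps. Longest linear sequence: 7 steps (1, 2, 3, 7, 11, 12, 13 from olivetol; the sequence 4, 5, 6, 7, 11, 12, 13 from diester 7 is equally long).

Step 11 (key step). The cycloaddition may be too slow, because the alkyne carbon that must bond first carries a fully substituted ketal carbon. Thermal degradation of the acyl-transfer-prone pyranone would then compete, and any loss of regiocontrol would give the isomeric benzoate. Fallback, setting out from 12: dimethyl but-2-ynedioate, which is symmetrical and much more reactive so that no regiochemical question arises, in toluene at 110 °C should give dimethyl 3-[2,4-bis(benzyloxy)-6-pentylphenoxy]-5-methoxyphthalate F1 after loss of CO2. LiOH (1 equiv) in aqueous THF should hydrolyse only the ester that has a free ortho position, giving 3-[2,4-bis(benzyloxy)-6-pentylphenoxy]-5-methoxy-2-(methoxycarbonyl)benzoic acid F2. (COCl)2 with catalytic DMF converts this to methyl 2-[2,4-bis(benzyloxy)-6-pentylphenoxy]-6-(chlorocarbonyl)-4-methoxybenzoate F3. Coupling with n-BuMgCl and Fe(acac)3 (cat.) in THF at −78 °C should give ketone 21, where the route is rejoined, and step 12 is then not needed.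

Step 6. Intermolecular acylation (oligomerisation) of the bis(acid chloride) or cleavage of the enol ether by HCl may outrun ring closure, and the chloropyranone is moisture-sensitive. Fallback, setting out from 9: Ac2O at rt should give the cyclic anhydride 4-methoxy-2H-pyran-2,6(3H)-dione F4. Heating F4 with phenol 6 in toluene without base (the anhydride is too acidic for amine catalysis) should open it at the non-conjugated carbonyl to (E)-5-[2,4-bis(benzyloxy)-6-pentylphenoxy]-3-methoxy-5-oxopent-2-enoic acid F5. (COCl)2 and then Et3N should close F5 by intramolecular O-acylation to 12, where the route is rejoined, so that 11 and step 7 are bypassed.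

Step 7. The di-ortho-substituted phenoxide may react slowly, so that base or traces of water consume the chloropyranone, or a second phenoxide may attack the product and transfer the acyl group with ring opening. Fallback, setting out from 11: the order of ether formation and cycloaddition is reversed. Heating 11 with 18 in o-xylene at 160 °C should give methyl 2-chloro-6-(2-butyl-1,3-dioxolan-2-yl)-4-methoxybenzoate F6 after loss of CO2. Palladium-catalysed C–O coupling of F6 with 6 (Pd(OAc)2, 2-di-tert-butylphosphino-2',4',6'-triisopropylbiphenyl, K3PO4, toluene, 100 °C) should give 20, where the route is rejoined.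

Step 9. The unprotected terminal ynone may suffer conjugate addition of the diol unit or polymerise under the Lewis acid, and its volatility makes losses likely. Fallback, setting out from 13: the alkyne terminus is blocked before oxidation. n-BuLi (2 equiv) and TMSCl give 3-(trimethylsilyloxy)-1-(trimethylsilyl)hept-1-yne F7, whose O-silyl group is removed on dilute acid work-up to give 1-(trimethylsilyl)hept-1-yn-3-ol F8. Dess–Martin oxidation gives 1-(trimethylsilyl)hept-1-yn-3-one F9, and conventional ketalisation (ethylene glycol, TsOH, benzene, Dean–Stark), in which the silyl group shields the β-carbon, gives 2-butyl-2-[(trimethylsilyl)ethynyl]-1,3-dioxolane F10. K2CO3 in MeOH removes the silyl group to give 15, where the route is rejoined.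

Step 13. The aryl ketone may be over-reduced to the benzylic alcohol, which would lactonise onto the ester and be lost, or the benzyl ether ortho to the ether oxygen may cleave incompletely. Fallback, setting out from 20: the last two steps are exchanged so that no ketone is present during hydrogenolysis. H2 and Pd/C in EtOAc should give methyl 6-(2-butyl-1,3-dioxolan-2-yl)-2-(2,4-dihydroxy-6-pentylphenoxy)-4-methoxybenzoate F11, and brief treatment of F11 with dilute HCl in THF at rt under argon should give 22 directly.

**Further compounds**

F1 | step 11 | dimethyl 3-[2,4-bis(benzyloxy)-6-pentylphenoxy]-5-methoxyphthalate | CCCCCc1cc(OCc2ccccc2)cc(OCc2ccccc2)c1Oc1cc(OC)cc(C(=O)OC)c1C(=O)OC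
F2 | step 11 | 3-[2,4-bis(benzyloxy)-6-pentylphenoxy]-5-methoxy-2-(methoxycarbonyl)benzoic acid | CCCCCc1cc(OCc2ccccc2)cc(OCc2ccccc2)c1Oc1cc(OC)cc(C(=O)O)c1C(=O)OC
F3 | step 11 | methyl 2-[2,4-bis(benzyloxy)-6-pentylphenoxy]-6-(chlorocarbonyl)-4-methoxybenzoate | CCCCCc1cc(OCc2ccccc2)cc(OCc2ccccc2)c1Oc1cc(OC)cc(C(=O)Cl)c1C(=O)OC
F4 | step 6 | 4-methoxy-2H-pyran-2,6(3H)-dione | COC1=CC(=O)OC(=O)C1
F5 | step 6 | (E)-5-[2,4-bis(benzyloxy)-6-pentylphenoxy]-3-methoxy-5-oxopent-2-enoic acid | OC(=O)/C=C(/OC)CC(=O)Oc1c(CCCCC)cc(OCc2ccccc2)cc1OCc1ccccc1
F6 | step 7 | methyl 2-chloro-6-(2-butyl-1,3-dioxolan-2-yl)-4-methoxybenzoate | CCCCC1(c2cc(OC)cc(Cl)c2C(=O)OC)OCCO1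
F7 | step 9 | 3-(trimethylsilyloxy)-1-(trimethylsilyl)hept-1-yne (racemic) | CCCCC(O[Si](C)(C)C)C#C[Si](C)(C)C
F8 | step 9 | 1-(trimethylsilyl)hept-1-yn-3-ol (racemic) | CCCCC(O)C#C[Si](C)(C)C
F9 | step 9 | 1-(trimethylsilyl)hept-1-yn-3-one | CCCCC(=O)C#C[Si](C)(C)C
F10 | step 9 | 2-butyl-2-[(trimethylsilyl)ethynyl]-1,3-dioxolane | CCCCC1(C#C[Si](C)(C)C)OCCO1
F11 | step 13 | methyl 6-(2-butyl-1,3-dioxolan-2-yl)-2-(2,4-dihydroxy-6-pentylphenoxy)-4-methoxybenzoate | CCCCCc1cc(O)cc(O)c1Oc1cc(OC)cc(C2(CCCC)OCCO2)c1C(=O)OC
A1 | alternative 1 | 7-methoxy-5-pentanoyl-2'-pentylspiro[1,3-benzodioxine-2,1'-cyclohexa-2',5'-diene]-4,4'-dione (racemic) | CCCCCC1=CC(=O)C=CC12OC(=O)c3c(O2)cc(OC)cc3C(=O)CCCC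
A2 | alternative 1 | 8-hydroxy-3-methoxy-1-pentanoyl-6-pentyl-11H-dibenzo[b,e][1,4]dioxepin-11-one | CCCCCc1cc(O)cc2OC(=O)c3c(cc(OC)cc3C(=O)CCCC)Oc12
A3 | alternative 2 | methyl 2-{[(E)-2-(2-diazoacetyl)hept-1-en-1-yl]oxy}-4-methoxy-6-pentanoylbenzoate | [N-]=[N+]=CC(=O)/C(CCCCC)=C/Oc1cc(OC)cc(C(=O)CCCC)c1C(=O)OC
A4 | alternative 2 | (ethynyloxy)tri(propan-2-yl)silane | C#CO[Si](C(C)C)(C(C)C)C(C)C
A5 | alternative 2 | methyl 2-{2-hydroxy-6-pentyl-4-[(triisopropylsilyl)oxy]phenoxy}-4-methoxy-6-pentanoylbenzoate | CCCCCc1cc(O[Si](C(C)C)(C(C)C)C(C)C)cc(O)c1Oc1cc(OC)cc(C(=O)CCCC)c1C(=O)OC
A6 | alternative 3 | hept-1-yn-3-yl 3-[2,4-bis(benzyloxy)-6-pentylphenoxy]prop-2-ynoate (racemic) | CCCCCc1cc(OCc2ccccc2)cc(OCc2ccccc2)c1OC#CC(=O)OC(CCCC)C#C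
A7 | alternative 3 | methoxyethyne | COC#C
A8 | alternative 3 | 7-[2,4-bis(benzyloxy)-6-pentylphenoxy]-3-butyl-5-methoxy-2-benzofuran-1(3H)-one (racemic) | CCCCCc1cc(OCc2ccccc2)cc(OCc2ccccc2)c1Oc1cc(OC)cc2C(CCCC)OC(=O)c12
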